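**Retrosynthetic overview**
- The target is traced back to a β-keto-δ-lactone in which rings C and D are closed last by transannular C8–C14 alkylation, followed by C11=C12 hydrogenation, C16 methylenation and release of the C6 alcohol.
- The strategy rests on the seven-membered ring C8–C9–C11–C12–C13–C16–C15 inside the bicyclo[3.2.1]octane: its C15 ketone adjoins C8, which carries the C7 lactone carbonyl, and C14 is the one-carbon bridge.
- That ring and the δ-lactone (C7–O–C20–C10–C9–C8) form together from ring-A dienyl siloxyvinyldiazoacetate 23 by Rh-carbenoid cyclopropanation of C9=C11 and Cope rearrangement (bonds C8–C9 and C13–C16).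
- 23 comes from the fully substituted ring A: C9 aldehyde → Takai/Suzuki diene; C20 alcohol → acetoacetate → diazo transfer → enol silylation.
- Ring A comes from (S)-carvone: C4 by reductive hydroxymethylation, C10 by two enolate alkylations, C5–C6 by epoxide homologation, C1–OAc by Criegee rearrangement of the isopropenyl group. Ring order: A, then lactone plus seven-membered ring, then C/D.

Key step: step 18

Assumption: ent-kaurane numbering is used for all compounds (C19 = acetoxymethyl carbon on C4, C18 = methyl); minor diastereomers from steps 1 and 5 are removed by chromatography.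

**Route**

Step 1
Reactants: 1 (S)-(+)-carvone
Product: 3 (2S,5S)-2-(hydroxymethyl)-2-methyl-5-(prop-1-en-2-yl)cyclohexan-1-one, via lithium enolate 2 (not isolated)
Conditions: L-Selectride, THF, −78 °C; then monomeric CH2O, −78 → −40 °C; aq. NH4Cl
Reagents that add atoms: formaldehyde, C=O
Why: Conjugate hydride reduction gives the C4–C5 enolate regiospecifically, and the aldol with formaldehyde (reductive aldol) should follow axial attack on the half-chair with equatorial isopropenyl, so the new CH2OH (C19) enters cis to the isopropenyl group.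

Step 2
Reactants: 3 hydroxymethyl ketone
Product: 4 TBS ether of 3
Conditions: TBSCl, imidazole, DMF, rt
Reagents that add atoms: tert-butyldimethylsilyl chloride, CC(C)(C)[Si](C)(C)Cl
Why: Standard silylation of the primary alcohol, which also blocks retro-aldol loss of formaldehyde in the later base steps.

Step 3
Reactants: 4 TBS ether
Product: 6 C10 SEM-oxymethyl ketone (C10 epimers), via lithium enolate 5 (not isolated)
Conditions: LDA, THF, −78 °C; then SEMCl, DMPU, −78 → 0 °C
Reagents that add atoms: 2-(trimethylsilyl)ethoxymethyl chloride, C[Si](C)(C)CCOCCl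
Why: Deprotonation can occur only at C10 because C4 is quaternary, and the lithium enolate is C-alkylated by the chloromethyl ether (enolate alkylation); the C10 configuration is irrelevant because step 4 planarises it.

Step 4
Reactants: 6 C10 SEM-oxymethyl ketone
Product: 8 trimethylsilyl enol ether (C5=C10), via lithium enolate 7 (not isolated)
Conditions: LDA, THF, −78 °C; then TMSCl, Et3N, −78 → 0 °C
Reagents that add atoms: chlorotrimethylsilane, C[Si](C)(C)Cl
Why: Regiospecific enolisation toward the only remaining α-hydrogen and O-silylation at low temperature (silyl enol ether formation), which should outrun β-elimination of the alkoxymethyl group.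

Step 5
Reactants: 8 trimethylsilyl enol ether
Product: 9 β-keto acetal (C10 carries CH2OSEM cis and CH(OMe)2 trans to the C1 isopropenyl)
Conditions: HC(OMe)3, TMSOTf (10 mol %), CH2Cl2, −78 °C
Reagents that add atoms: trimethyl orthoformate, COC(OC)OC
Why: Mukaiyama-type addition of the silyl enol ether to the dimethoxycarbenium ion; the electrophile should add to C10 anti to the pseudoaxial isopropenyl group on C1, so C9 ends trans and C20 cis to it, which sets the C10 quaternary centre.

Step 6
Reactants: 9 β-keto acetal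
Product: 10 C5 spiro-epoxide
Conditions: Me3S+ I−, KHMDS, THF, 0 °C → rt
Reagents that add atoms: trimethylsulfonium iodide, C[S+](C)C.[I-]
Why: Corey–Chaykovsky epoxidation; the ketone has no α-hydrogen and cannot enolise, and the small sulfonium methylide should still reach a carbonyl flanked by two quaternary carbons, while the configuration of the spiro carbon is erased in step 9.

Step 7
Reactants: 10 C5 spiro-epoxide
Product: 11 C19 alcohol
Conditions: TBAF, THF, 0 °C → rt
Reagents that add atoms: none
Why: Fluoride cleavage of the primary TBS ether; the SEM ether, the acetal and the epoxide are stable to TBAF at this temperature.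

Step 8
Reactants: 11 C19 alcohol
Product: 13 C1/C19 diacetate epoxide, via methoxy hydroperoxide 12 (not isolated)
Conditions: O3, CH2Cl2/MeOH 4:1, −78 °C (Sudan Red end point); then Ac2O, Et3N, DMAP (cat.), CH2Cl2, 0 °C → rt
Reagents that add atoms: ozone, [O-][O+]=O; methanol, CO; acetic anhydride, CC(=O)OC(C)=O
Why: Ozonolysis in methanol gives the α-methoxy hydroperoxide, whose peracetate undergoes Criegee rearrangement with migration of the secondary ring carbon C1 and retention, so the isopropenyl group becomes the C1 acetate; the free C19 alcohol is acetylated in the same pot.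

Step 9
Reactants: 13 C1/C19 diacetate epoxide
Product: 14 C6 alcohol (H5 trans to C19 and C20)
Conditions: Cp2TiCl2 (20 mol %), Mn, 2,4,6-collidine·HCl, 1,4-cyclohexadiene, THF, rt
Reagents that add atoms: none
Why: Titanocene(III) reductive epoxide opening (Nugent–RajanBabu type, catalytic variant) gives the tertiary C5 radical and the primary alkoxide, and hydrogen transfer from cyclohexadiene should come from the ring face opposite the two flanking axial CH2O groups (C19, C20), setting H5 trans to them and C6 equatorial.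

Step 10
Reactants: 14 C6 alcohol
Product: 15 C6 TBDPS ether
Conditions: TBDPSCl, imidazole, DMAP (cat.), DMF, rt → 40 °C
Reagents that add atoms: tert-butyldiphenylsilyl chloride, CC(C)(C)[Si](Cl)(c1ccccc1)c1ccccc1
Why: Silylation of the only free hydroxyl with an acid-stable group that survives to the last step.

Step 11
Reactants: 15 C6 TBDPS ether
Product: 16 C9 aldehyde
Conditions: TsOH·H2O (cat.), acetone/H2O 10:1, 40 °C
Reagents that add atoms: water, O
Why: Acid-catalysed acetal hydrolysis frees the non-enolisable C9 aldehyde while the acetates, the SEM ether and the TBDPS ether are unaffected.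

Step 12
Reactants: 16 C9 aldehyde
Product: 17 (E)-C9=C11 vinyl iodide
Conditions: CrCl2, CHI3, THF, 0 °C → rt
Reagents that add atoms: iodoform, IC(I)I
Why: Takai olefination converts the hindered aldehyde into the (E)-vinyl iodide under non-basic conditions that tolerate the acetates.

Step 13
Reactants: 17 (E)-C9=C11 vinyl iodide; 18 (E)-3-(tert-butyldimethylsilyloxy)prop-1-enylboronic acid pinacol ester
Product: 19 (E,E)-diene (C9=C11–C12=C13–C14H2OTBS)
Conditions: Pd(PPh3)4 (5 mol %), aq. K3PO4, THF, rt, degassed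
Reagents that add atoms: none
Why: Suzuki–Miyaura coupling of two sp2 partners proceeds with retention of both alkene geometries and gives the (E,E)-diene.

Step 14
Reactants: 19 (E,E)-diene
Product: 20 C20 alcohol
Conditions: MgBr2·OEt2, MeNO2/Et2O, rt
Reagents that add atoms: none
Why: Chelation-assisted Lewis acid cleavage of the SEM formaldehyde acetal by MgBr2, conditions that leave acetates, TBS and TBDPS ethers and the diene alone.

Step 15
Reactants: 20 C20 alcohol
Product: 21 C20 acetoacetate
Conditions: 2,2,6-trimethyl-4H-1,3-dioxin-4-one, toluene, 110 °C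
Reagents that add atoms: 2,2,6-trimethyl-4H-1,3-dioxin-4-one, CC1=CC(=O)OC(C)(C)O1
Why: Thermal retro-[4+2] of the dioxinone gives acetylketene, which acylates the hindered neopentyl alcohol under neutral conditions (acetoacetylation) before the neighbouring C1 acetate can migrate.

Step 16
Reactants: 21 C20 acetoacetate
Product: 22 C20 diazoacetoacetate
Conditions: 4-acetamidobenzenesulfonyl azide, Et3N, MeCN, 0 °C → rt
Reagents that add atoms: 4-acetamidobenzenesulfonyl azide, CC(=O)Nc1ccc(cc1)S(=O)(=O)N=[N+]=[N-]
Why: Regitz diazo transfer to the active methylene group.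

Step 17
Reactants: 22 C20 diazoacetoacetate
Product: 23 ring-A dienyl siloxyvinyldiazoacetate
Conditions: TBSOTf, Et3N, CH2Cl2, 0 °C
Reagents that add atoms: tert-butyldimethylsilyl trifluoromethanesulfonate, CC(C)(C)[Si](C)(C)OS(=O)(=O)C(F)(F)F
Why: Soft enolisation and O-silylation of the methyl ketone give the 3-siloxy-2-diazobut-3-enoate (vinylcarbenoid precursor).

Step 18
Reactants: 23 ring-A dienyl siloxyvinyldiazoacetate
Product: 25 lactone-fused cycloheptadiene silyl enol ether, via cis-divinylcyclopropane 24 (not isolated)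
Conditions: Rh2(S-PTAD)4 (1 mol %), PhCF3, slow addition of 23, 0 °C → rt; then 50 °C
Reagents that add atoms: none
Why: The rhodium(II) carbenoid formed at C8 by loss of N2 cyclopropanates the proximal C9=C11 bond through the C7–O–C20–C10 tether (closing the six-membered lactone by C8–C9 bond formation, with the ester forced cis to C10 and hence the siloxyvinyl group cis to the C12=C13 vinyl group), and cis-divinylcyclopropane 24 then undergoes a boat Cope rearrangement that breaks C8–C11 and forms C13–C16, closing the seven-membered ring as a [3,3] shift. The closest known reaction type is the Rh(II)-catalysed tandem cyclopropanation/Cope rearrangement (formal [4+3]) of siloxyvinyldiazoacetates with dienes, including ester-tethered dienes. C9 is set by the face of C9=C11 that is attacked: with C20 held over the alkene, the diene arm should lie along the C10–C1 bond (CH–OAc flank) and not along the C10–C5 bond, which carries CH2OTBDPS next to the C4 quaternary centre, and the chiral carboxylate catalyst is chosen to reinforce this sense. C13 follows stereospecifically from the (E)-C12=C13 geometry through the boat transition state, which places C14 exo and cis to C10 across the ring. The step needs site selectivity for C9=C11 over C12=C13, secured by the tether (six- versus eight-membered lactone), and the cis-divinyl arrangement, secured by the tether together with the (E)-C9=C11 geometry.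

Step 19
Reactants: 25 lactone-fused cycloheptadiene silyl enol ether
Product: 27 β-keto lactone C14 alcohol (C8 epimers/enol), via keto lactone silyl ether 26 (not isolated)
Conditions: 1 M aq. HCl, THF, 0 °C → rt
Reagents that add atoms: none
Why: Acid hydrolysis cleaves the vinylogous silyl ester (enol ether) first and then the primary TBS ether, while the TBDPS ether and the acetates should survive.

Step 20
Reactants: 27 β-keto lactone C14 alcohol
Product: 28 C14 mesylate
Conditions: MsCl, Et3N, CH2Cl2, −40 °C
Reagents that add atoms: methanesulfonyl chloride, CS(Cl)(=O)=O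
Why: Mesylation of the primary alcohol is fast at low temperature, where the β-keto lactone enol is not sulfonylated.

Step 21
Reactants: 28 C14 mesylate
Product: 29 bicyclo[3.2.1]octene keto lactone (C11=C12)
Conditions: Cs2CO3, MeCN, 50 °C
Reagents that add atoms: none
Why: Intramolecular C-alkylation of the β-keto lactone enolate (exo-tet displacement); C14 is held on C13 on the face cis to C10 and can bond only to that face of C8, which closes rings C and D and sets the C8 quaternary centre, whereas O-alkylation would need a bridgehead enol ether.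

Step 22
Reactants: 29 bicyclo[3.2.1]octene keto lactone
Product: 30 saturated keto lactone
Conditions: H2 (1 atm), 10 % Pd/C, EtOAc, rt
Reagents that add atoms: none
Why: Heterogeneous hydrogenation of the only C=C bond (C11=C12); no stereocentre is created.

Step 23
Reactants: 30 saturated keto lactone
Product: 32 6-O-TBDPS ether of the target, via Mannich base 31 (not isolated)
Conditions: paraformaldehyde, N-methylanilinium trifluoroacetate, THF, reflux
Reagents that add atoms: formaldehyde (from paraformaldehyde), C=O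
Why: Mannich-type α-methylenation; the C15 ketone can enolise only toward C16 because C8 is quaternary, and the Mannich base eliminates N-methylaniline in situ to give the exocyclic enone.

Step 24
Reactants: 32 6-O-TBDPS ether of the target
Product: 33 CNP0105570.2 (target)
Conditions: HF·pyridine, pyridine, THF, 0 °C → rt
Reagents that add atoms: none
Why: Fluoride desilylation under buffered acidic conditions that should spare the enone, the lactone and both acetates.

**Compound list**

1 | (S)-(+)-carvone | CC1=CC[C@@H](CC1=O)C(C)=C | starting material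
2 | lithium enolate of (S)-dihydrocarvone (C4=C5 enolate) | C1[C@@H](C(C)=C)CCC(C)=C1[O-].[Li+] | intermediate (not isolated)
3 | (2S,5S)-2-(hydroxymethyl)-2-methyl-5-(prop-1-en-2-yl)cyclohexan-1-one (CH2OH cis to isopropenyl) | C1[C@@H](C(C)=C)CC[C@@](C)(CO)C1=O | intermediate
4 | TBS ether of 3 | C1[C@@H](C(C)=C)CC[C@@](C)(CO[Si](C)(C)C(C)(C)C)C1=O | intermediate
5 | lithium enolate of 4 (C5=C10) | C=1[C@@H](C(C)=C)CC[C@@](C)(CO[Si](C)(C)C(C)(C)C)C=1[O-].[Li+] | intermediate (not isolated)
6 | C10 SEM-oxymethyl ketone, C10 epimers | C[Si](C)(C)CCOCOCC1[C@@H](C(C)=C)CC[C@@](C)(CO[Si](C)(C)C(C)(C)C)C1=O | intermediate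
7 | lithium enolate of 6 | C[Si](C)(C)CCOCOCC=1[C@@H](C(C)=C)CC[C@@](C)(CO[Si](C)(C)C(C)(C)C)C=1[O-].[Li+] | intermediate (not isolated)
8 | trimethylsilyl enol ether (C5=C10) | C[Si](C)(C)CCOCOCC=1[C@@H](C(C)=C)CC[C@@](C)(CO[Si](C)(C)C(C)(C)C)C=1O[Si](C)(C)C | intermediate
9 | β-keto acetal; C10: CH2OSEM (C20) cis, CH(OMe)2 (C9) trans to isopropenyl | C[Si](C)(C)CCOCOC[C@@]1(C(OC)OC)[C@@H](C(C)=C)CC[C@@](C)(CO[Si](C)(C)C(C)(C)C)C1=O | intermediate
10 | C5 spiro-epoxide (expected epimer from axial attack drawn; either epimer converges in step 9) | C[Si](C)(C)CCOCOC[C@@]1(C(OC)OC)[C@@H](C(C)=C)CC[C@@](C)(CO[Si](C)(C)C(C)(C)C)[C@]13CO3 | intermediate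
11 | C19 alcohol | C[Si](C)(C)CCOCOC[C@@]1(C(OC)OC)[C@@H](C(C)=C)CC[C@@](C)(CO)[C@]13CO3 | intermediate
12 | α-methoxy hydroperoxide at C1 side chain | C[Si](C)(C)CCOCOC[C@@]1(C(OC)OC)[C@@H](C(C)(OC)OO)CC[C@@](C)(CO)[C@]13CO3 | intermediate (not isolated)
13 | C1/C19 diacetate epoxide | C[Si](C)(C)CCOCOC[C@@]1(C(OC)OC)[C@@H](OC(C)=O)CC[C@@](C)(COC(C)=O)[C@]13CO3 | intermediate
14 | C6 alcohol, H5 trans to C19/C20 | C[Si](C)(C)CCOCOC[C@@]1(C(OC)OC)[C@@H](OC(C)=O)CC[C@@](C)(COC(C)=O)[C@H]1CO | intermediate
15 | C6 TBDPS ether | C[Si](C)(C)CCOCOC[C@@]1(C(OC)OC)[C@@H](OC(C)=O)CC[C@@](C)(COC(C)=O)[C@H]1CO[Si](c2ccccc2)(c3ccccc3)C(C)(C)C | intermediate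
16 | C9 aldehyde | C[Si](C)(C)CCOCOC[C@@]1(C=O)[C@@H](OC(C)=O)CC[C@@](C)(COC(C)=O)[C@H]1CO[Si](c2ccccc2)(c3ccccc3)C(C)(C)C | intermediate
17 | (E)-C9=C11 vinyl iodide | C[Si](C)(C)CCOCOC[C@@]1(/C=C/I)[C@@H](OC(C)=O)CC[C@@](C)(COC(C)=O)[C@H]1CO[Si](c2ccccc2)(c3ccccc3)C(C)(C)C | intermediate
18 | (E)-3-(tert-butyldimethylsilyloxy)prop-1-enylboronic acid pinacol ester | CC(C)(C)[Si](C)(C)OC/C=C/B1OC(C)(C)C(C)(C)O1 | starting material
19 | (E,E)-diene, C20 SEM ether | C[Si](C)(C)CCOCOC[C@@]1(/C=C/C=C/CO[Si](C)(C)C(C)(C)C)[C@@H](OC(C)=O)CC[C@@](C)(COC(C)=O)[C@H]1CO[Si](c2ccccc2)(c3ccccc3)C(C)(C)C | intermediate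
20 | C20 alcohol | OC[C@@]1(/C=C/C=C/CO[Si](C)(C)C(C)(C)C)[C@@H](OC(C)=O)CC[C@@](C)(COC(C)=O)[C@H]1CO[Si](c2ccccc2)(c3ccccc3)C(C)(C)C | intermediate
21 | C20 acetoacetate | CC(=O)CC(=O)OC[C@@]1(/C=C/C=C/CO[Si](C)(C)C(C)(C)C)[C@@H](OC(C)=O)CC[C@@](C)(COC(C)=O)[C@H]1CO[Si](c2ccccc2)(c3ccccc3)C(C)(C)C | intermediate
22 | C20 diazoacetoacetate | CC(=O)C(=[N+]=[N-])C(=O)OC[C@@]1(/C=C/C=C/CO[Si](C)(C)C(C)(C)C)[C@@H](OC(C)=O)CC[C@@](C)(COC(C)=O)[C@H]1CO[Si](c2ccccc2)(c3ccccc3)C(C)(C)C | intermediate
23 | ring-A dienyl siloxyvinyldiazoacetate (key-step precursor) | C=C(O[Si](C)(C)C(C)(C)C)C(=[N+]=[N-])C(=O)OC[C@@]1(/C=C/C=C/CO[Si](C)(C)C(C)(C)C)[C@@H](OC(C)=O)CC[C@@](C)(COC(C)=O)[C@H]1CO[Si](c2ccccc2)(c3ccccc3)C(C)(C)C | intermediate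
24 | cis-divinylcyclopropane fused to the δ-lactone | O=C1OC[C@]2([C@@H](OC(C)=O)CC[C@@](C)(COC(C)=O)[C@H]2CO[Si](c4ccccc4)(c5ccccc5)C(C)(C)C)[C@@H]3[C@@H](/C=C/CO[Si](C)(C)C(C)(C)C)[C@]13C(O[Si](C)(C)C(C)(C)C)=C | intermediate (not isolated)
25 | lactone-fused cycloheptadiene silyl enol ether (key-step product) | O=C1OC[C@]2([C@@H](OC(C)=O)CC[C@@](C)(COC(C)=O)[C@H]2CO[Si](c4ccccc4)(c5ccccc5)C(C)(C)C)[C@@H]3C=C[C@H](CO[Si](C)(C)C(C)(C)C)CC(O[Si](C)(C)C(C)(C)C)=C13 | intermediate
26 | β-keto lactone, C14 TBS ether (C8 epimers/enol) | O=C1OC[C@]2([C@@H](OC(C)=O)CC[C@@](C)(COC(C)=O)[C@H]2CO[Si](c4ccccc4)(c5ccccc5)C(C)(C)C)[C@@H]3C=C[C@H](CO[Si](C)(C)C(C)(C)C)CC(=O)C13 | intermediate (not isolated)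
27 | β-keto lactone C14 alcohol (C8 epimers/enol) | O=C1OC[C@]2([C@@H](OC(C)=O)CC[C@@](C)(COC(C)=O)[C@H]2CO[Si](c4ccccc4)(c5ccccc5)C(C)(C)C)[C@@H]3C=C[C@H](CO)CC(=O)C13 | intermediate
28 | C14 mesylate | O=C1OC[C@]2([C@@H](OC(C)=O)CC[C@@](C)(COC(C)=O)[C@H]2CO[Si](c4ccccc4)(c5ccccc5)C(C)(C)C)[C@@H]3C=C[C@H](COS(C)(=O)=O)CC(=O)C13 | intermediate
29 | bicyclo[3.2.1]octene keto lactone (C11=C12) | C1C(=O)[C@]23C[C@H]1C=C[C@H]2[C@]1(COC3=O)[C@@H](OC(C)=O)CC[C@@](C)(COC(C)=O)[C@H]1CO[Si](c4ccccc4)(c5ccccc5)C(C)(C)C | intermediate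
30 | saturated keto lactone | C1C(=O)[C@]23C[C@H]1CC[C@H]2[C@]1(COC3=O)[C@@H](OC(C)=O)CC[C@@](C)(COC(C)=O)[C@H]1CO[Si](c4ccccc4)(c5ccccc5)C(C)(C)C | intermediate
31 | C16 Mannich base (C16 epimers) | CN(c6ccccc6)CC1C(=O)[C@]23C[C@H]1CC[C@H]2[C@]1(COC3=O)[C@@H](OC(C)=O)CC[C@@](C)(COC(C)=O)[C@H]1CO[Si](c4ccccc4)(c5ccccc5)C(C)(C)C | intermediate (not isolated)
32 | 6-O-TBDPS ether of the target | C=C1C(=O)[C@]23C[C@H]1CC[C@H]2[C@]1(COC3=O)[C@@H](OC(C)=O)CC[C@@](C)(COC(C)=O)[C@H]1CO[Si](c4ccccc4)(c5ccccc5)C(C)(C)C | intermediate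
33 | CNP0105570.2, (1S,4R,5R,8S,9S,10S,13R) in ent-kaurane numbering | C=C1C(=O)[C@]23C[C@H]1CC[C@H]2[C@]1(COC3=O)[C@@H](OC(C)=O)CC[C@@](C)(COC(C)=O)[C@H]1CO | target

**Totals**

Total step count: 24. Longest linear sequence: 24 steps from (S)-carvone (boronate 18 is purchased).

**Steps most likely to fail**

Step 18. The vinylcarbenoid may attack C9=C11 from the wrong face (wrong C9 relative to C10), or be diverted into C–H insertion or reaction at its vinylogous terminus before it reaches the hindered alkene. The fallback separates carbene transfer from the rearrangement. It sets out from diazoacetoacetate 22: intramolecular cyclopropanation of this acceptor/acceptor diazo compound (Rh2(esp)2 or a copper(I) bisoxazoline catalyst, toluene, 60–80 °C) should give the acetylcyclopropane δ-lactone F1, with the acetyl group cis to the C12=C13 vinyl group for the same tether reason. Enol silylation of F1 (TBSOTf, Et3N) then gives the cis-divinylcyclopropane 24, which rearranges on warming, and the route is rejoined at 25.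

Step 9. Hydrogen transfer to the C5 radical may occur from the wrong face, or the radical may be diverted by a 1,5-hydrogen shift from the SEM methylene or by loss of the titanium alkoxide to give the alkene. The fallback replaces the radical by a stereospecific 1,2-hydride shift. It sets out from epoxide 13: Meinwald rearrangement with the bulky Lewis acid MABR (methylaluminium bis(4-bromo-2,6-di-tert-butylphenoxide), CH2Cl2, −78 °C) should give the C6 aldehyde F2, the hydride migrating to C5 anti to the departing equatorial oxygen. Immediate NaBH4 reduction (MeOH, 0 °C) then returns to alcohol 14.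

Step 21. The transannular displacement may be slow, letting β-elimination of the mesylate toward C13 or O-alkylation take over. The fallback forms the C8–C14 bond by a reversible carbonyl addition instead. It sets out from alcohol 27: hydrogenation of C11=C12 (H2, Pd/C) gives the saturated keto alcohol F3, Dess–Martin oxidation gives the keto aldehyde F4, and intramolecular aldol addition of the β-keto lactone to the C14 aldehyde (DBU, CH2Cl2) gives the bridged aldol F5. The C14 hydroxyl is then removed by Barton–McCombie deoxygenation through the thiocarbonylimidazolide F6 (1,1'-thiocarbonyldiimidazole, DMAP, toluene, 80 °C; then Bu3SnH, AIBN, 90 °C), and the route is rejoined at 30.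

Further compounds
F1 | step 18 | acetylcyclopropane δ-lactone (acetyl cis to the C12=C13 vinyl group) | O=C1OC[C@]2([C@@H](OC(C)=O)CC[C@@](C)(COC(C)=O)[C@H]2CO[Si](c4ccccc4)(c5ccccc5)C(C)(C)C)[C@@H]3[C@@H](/C=C/CO[Si](C)(C)C(C)(C)C)[C@]13C(C)=O
F2 | step 9 | C6 aldehyde (H5 trans to C19/C20) | C[Si](C)(C)CCOCOC[C@@]1(C(OC)OC)[C@@H](OC(C)=O)CC[C@@](C)(COC(C)=O)[C@H]1C=O
F3 | step 21 | saturated β-keto lactone C14 alcohol | O=C1OC[C@]2([C@@H](OC(C)=O)CC[C@@](C)(COC(C)=O)[C@H]2CO[Si](c4ccccc4)(c5ccccc5)C(C)(C)C)[C@@H]3CC[C@H](CO)CC(=O)C13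
F4 | step 21 | saturated β-keto lactone C14 aldehyde | O=C1OC[C@]2([C@@H](OC(C)=O)CC[C@@](C)(COC(C)=O)[C@H]2CO[Si](c4ccccc4)(c5ccccc5)C(C)(C)C)[C@@H]3CC[C@H](C=O)CC(=O)C13
F5 | step 21 | bridged aldol with C14 hydroxyl (C14 epimers) | C1C(=O)[C@]23C(O)[C@H]1CC[C@H]2[C@]1(COC3=O)[C@@H](OC(C)=O)CC[C@@](C)(COC(C)=O)[C@H]1CO[Si](c4ccccc4)(c5ccccc5)C(C)(C)C
F6 | step 21 | C14 O-thiocarbonylimidazolide | C1C(=O)[C@]23C(OC(=S)n6ccnc6)[C@H]1CC[C@H]2[C@]1(COC3=O)[C@@H](OC(C)=O)CC[C@@](C)(COC(C)=O)[C@H]1CO[Si](c4ccccc4)(c5ccccc5)C(C)(C)C
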